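**Retrosynthetic overview**
- The strategy rests on ring A (the phenol ring): three neighbouring carbons carry C1–OH, C2–O–aryl and C3–Br, and the two oxygens are not equivalent. This is the substitution pattern of the cis-dihydrodiol that toluene dioxygenase makes from bromobenzene, in which the two hydroxyls can be told apart.
- Disconnections, backwards: C4–Br and C6–Br (phenol-directed bromination); the phenol from a C1 carbinol (oxidation to a dienone, then tautomerisation); the C2–O–aryl bond to ring B (alkoxide plus aryl(mesityl)iodonium salt); C1–O and C2–O of ring A (enzymatic cis-dihydroxylation of bromobenzene).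
- Ring order: no ring is built. Ring A is bromobenzene, de-aromatised in step 1 and re-aromatised in step 6; ring B comes intact from 2,4-dibromo-1-iodobenzene.

Key step: step 1

Assumption: the target is achiral, so the (1S,2S) configuration of the diol is carried as the enzyme delivers it and disappears on aromatisation; the recombinant strain is taken to be on hand as a culture and is a biocatalyst, not a starting material.

**Step 1**
Reactants: 1 bromobenzene
Product: 2 (1S,2S)-3-bromocyclohexa-3,5-diene-1,2-diol
Conditions: E. coli JM109 (pDTG601) whole cells, IPTG induction, glucose feed, air, mineral salts medium, pH 7, 30 °C; extraction with base-washed EtOAc; stored cold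
Reagents that add atoms: dioxygen, O=O
Why: Enzymatic arene cis-dihydroxylation: the mononuclear non-haem divalent iron site of toluene dioxygenase, fed with two electrons from NADH through the reductase, ferredoxin and Rieske [2Fe–2S] cluster, activates O2 and adds both oxygen atoms to one face of bromobenzene across the bond between the carbons ortho and meta to bromine, leaving a bromodiene. The closest known reaction type is the whole-cell toluene dioxygenase oxidation of monohalobenzenes, an established preparative process. No ring is closed; two C–O bonds are formed. Both new stereocentres (C1 and C2) are fixed by the enzyme: same-face delivery makes them cis, and the pocket that holds the halogen gives the single (1S,2S) enantiomer. The step needs ortho/meta regioselectivity (not ipso/ortho or meta/para) and no further oxidation to the catechol; the first is imposed by substrate binding in the active site, the second by the recombinant host lacking the diol dehydrogenase. The C2 hydroxyl (next to the vinylic bromide) and the C1 hydroxyl (remote, less hindered) are thereby differentiated, which a catechol would not allow.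

**Step 2**
Reactants: 2 (1S,2S)-3-bromocyclohexa-3,5-diene-1,2-diol
Product: 3 (1S,6S)-2-bromo-6-{[tert-butyl(dimethyl)silyl]oxy}cyclohexa-2,4-dien-1-ol
Conditions: TBSCl (1.05 equiv), imidazole, DMF, −20 °C
Reagents that add atoms: tert-butyldimethylsilyl chloride (TBSCl), CC(C)(C)[Si](C)(C)Cl
Why: Regioselective mono-silylation: the C1 hydroxyl remote from bromine is less hindered and more nucleophilic than the C2 hydroxyl, which is flanked and inductively deactivated by the vinylic bromide, so one equivalent of TBSCl at low temperature should cap O1 only, as known for halobenzene cis-dihydrodiols; no stereocentre is touched.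

**Step 3**
Reactants: 4 2,4-dibromo-1-iodobenzene; 5 mesitylene
Product: 7 (2,4-dibromophenyl)(2,4,6-trimethylphenyl)iodonium trifluoromethanesulfonate, via hydroxy(triflyloxy)iodoarene 6 (not isolated)
Conditions: mCPBA, TfOH, CH2Cl2, 0 °C to rt; then mesitylene, 0 °C; precipitation with Et2O
Reagents that add atoms: trifluoromethanesulfonic acid, OS(=O)(=O)C(F)(F)F; mCPBA, OOC(=O)c1cccc(Cl)c1 (its oxygen stays in intermediate 6 only)
Why: One-pot diaryliodonium triflate synthesis: mCPBA/TfOH oxidises the iodoarene to a trivalent iodine electrophile, which substitutes mesitylene (electrophilic aromatic substitution) at its single kind of ring C–H, and the salt should precipitate from ether.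

**Step 4**
Reactants: 3 (1S,6S)-2-bromo-6-{[tert-butyl(dimethyl)silyl]oxy}cyclohexa-2,4-dien-1-ol; 7 (2,4-dibromophenyl)(2,4,6-trimethylphenyl)iodonium trifluoromethanesulfonate
Product: 9 tert-butyl{[(1S,6S)-5-bromo-6-(2,4-dibromophenoxy)cyclohexa-2,4-dien-1-yl]oxy}dimethylsilane, via sodium alkoxide 8 (not isolated)
Conditions: NaH (1.05 equiv), TBME, 0 °C, 10 min; then 7 (1.2 equiv), 0 °C to rt
Reagents that add atoms: sodium hydride, [Na+].[H-] (sodium of intermediate 8 only)
Why: Metal-free O-arylation of an alkoxide with a diaryliodonium salt: alkoxide 8 replaces triflate on trivalent iodine and ligand coupling should transfer the electron-poorer, ortho-brominated 2,4-dibromophenyl group to O2 while mesityl leaves as iodomesitylene; the C2–O bond of ring A is not broken, so its configuration is retained.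

**Step 5**
Reactants: 9 tert-butyl{[(1S,6S)-5-bromo-6-(2,4-dibromophenoxy)cyclohexa-2,4-dien-1-yl]oxy}dimethylsilane
Product: 10 (1S,6S)-5-bromo-6-(2,4-dibromophenoxy)cyclohexa-2,4-dien-1-ol
Conditions: TBAF, AcOH (1:1), THF, 0 °C; solution carried on without concentration to dryness
Reagents that add atoms: none
Why: Fluoride-induced desilylation; the acetic acid buffer keeps the medium near neutral, so the dienyl aryl ether should be neither eliminated by base nor ionised by acid.

**Step 6**
Reactants: 10 (1S,6S)-5-bromo-6-(2,4-dibromophenoxy)cyclohexa-2,4-dien-1-ol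
Product: 12 3-bromo-2-(2,4-dibromophenoxy)phenol, via dienone 11 (not isolated)
Conditions: Dess–Martin periodinane (1.1 equiv), pyridine, CH2Cl2, 0 °C
Reagents that add atoms: none
Why: Dess–Martin oxidation of the allylic secondary alcohol gives cyclohexa-2,4-dienone 11, which has an α-hydrogen at C6 and should enolise at once (keto–enol tautomerisation driven by aromatisation) to the phenol, erasing both stereocentres.

**Step 7**
Reactants: 12 3-bromo-2-(2,4-dibromophenoxy)phenol
Product: 14 3,4,6-tribromo-2-(2,4-dibromophenoxy)phenol, via para-monobrominated phenol 13 (not isolated)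
Conditions: Br2 (2.05 equiv), AcOH–CH2Cl2, 0 °C to rt
Reagents that add atoms: bromine, BrBr
Why: Electrophilic aromatic bromination: the free hydroxyl is the strongest donor and directs to its para (C4) and open ortho (C6) positions, C2 being blocked and C5 meta to it, while ring B is deactivated by two bromines, so two equivalents of Br2 should stop at the target.

**Compound list**
1 | bromobenzene | Brc1ccccc1 | starting material
2 | (1S,2S)-3-bromocyclohexa-3,5-diene-1,2-diol | O[C@H]1C=CC=C(Br)[C@H]1O | intermediate
3 | (1S,6S)-2-bromo-6-{[tert-butyl(dimethyl)silyl]oxy}cyclohexa-2,4-dien-1-ol | CC(C)(C)[Si](C)(C)O[C@H]1C=CC=C(Br)[C@H]1O | intermediate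
4 | 2,4-dibromo-1-iodobenzene | Brc1ccc(I)c(Br)c1 | starting material
5 | mesitylene (1,3,5-trimethylbenzene) | Cc1cc(C)cc(C)c1 | starting material
6 | 2,4-dibromo-1-[hydroxy(trifluoromethanesulfonyloxy)iodo]benzene | OI(OS(=O)(=O)C(F)(F)F)c1ccc(Br)cc1Br | intermediate
7 | (2,4-dibromophenyl)(2,4,6-trimethylphenyl)iodonium trifluoromethanesulfonate | Cc1cc(C)c([I+]c2ccc(Br)cc2Br)c(C)c1.[O-]S(=O)(=O)C(F)(F)F | intermediate
8 | sodium (1S,6S)-2-bromo-6-{[tert-butyl(dimethyl)silyl]oxy}cyclohexa-2,4-dien-1-olate | CC(C)(C)[Si](C)(C)O[C@H]1C=CC=C(Br)[C@H]1[O-].[Na+] | intermediate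
9 | tert-butyl{[(1S,6S)-5-bromo-6-(2,4-dibromophenoxy)cyclohexa-2,4-dien-1-yl]oxy}dimethylsilane | CC(C)(C)[Si](C)(C)O[C@H]1C=CC=C(Br)[C@H]1Oc1ccc(Br)cc1Br | intermediate
10 | (1S,6S)-5-bromo-6-(2,4-dibromophenoxy)cyclohexa-2,4-dien-1-ol | O[C@H]1C=CC=C(Br)[C@H]1Oc1ccc(Br)cc1Br | intermediate
11 | (6S)-5-bromo-6-(2,4-dibromophenoxy)cyclohexa-2,4-dien-1-one | O=C1C=CC=C(Br)[C@H]1Oc1ccc(Br)cc1Br | intermediate
12 | 3-bromo-2-(2,4-dibromophenoxy)phenol | Oc1cccc(Br)c1Oc1ccc(Br)cc1Br | intermediate
13 | 3,4-dibromo-2-(2,4-dibromophenoxy)phenol | Oc1ccc(Br)c(Br)c1Oc1ccc(Br)cc1Br | intermediate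
14 | 3,4,6-tribromo-2-(2,4-dibromophenoxy)phenol | Oc1c(Br)cc(Br)c(Br)c1Oc1ccc(Br)cc1Br | target

**Totals**
Total step count: 7. Longest linear sequence: 6 steps (steps 1, 2, 4, 5, 6, 7 from bromobenzene); step 3 is a one-step side branch.

**Steps most likely to fail**

Step 4 (O-arylation). Several processes could compete with aryl transfer:
- 1,2-migration of the silyl group between the cis oxygens in alkoxide 8, which would put ring B on the wrong oxygen;
- base-induced elimination with aromatisation of the diene;
- ortho-deprotonation of the iodonium salt to an aryne;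
- hydride-transfer oxidation of the alkoxide by the iodonium salt.

The fallback avoids the alkoxide altogether; it sets out from diol 2 and returns at phenol 12. Diol 2 is reduced at the disubstituted C5=C6 alkene with diimide (KO2CN=NCO2K, AcOH, MeOH, 0 °C) to (1S,2S)-3-bromocyclohex-3-ene-1,2-diol F1. The remote hydroxyl is silylated (TBSCl, imidazole, DMF, −10 °C) to (1S,6S)-2-bromo-6-{[tert-butyl(dimethyl)silyl]oxy}cyclohex-2-en-1-ol F2. Mitsunobu etherification with 2,4-dibromophenol (PPh3, DIAD, THF, 0 °C) forms the C2–O–aryl bond under neutral conditions with inversion, giving tert-butyl{[(1S,2R)-3-bromo-2-(2,4-dibromophenoxy)cyclohex-3-en-1-yl]oxy}dimethylsilane F3. Buffered TBAF/AcOH frees (1S,2R)-3-bromo-2-(2,4-dibromophenoxy)cyclohex-3-en-1-ol F4, Dess–Martin oxidation gives (2R)-3-bromo-2-(2,4-dibromophenoxy)cyclohex-3-en-1-one F5, and DDQ in dioxane at 80 °C dehydrogenates F5 through its dienol to phenol 12. The inverted C2 centre is of no consequence because it is erased.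

Step 5 (desilylation). Fluoride may act as a base and trigger β-elimination of 2,4-dibromophenoxide with aromatisation (loss of ring B), or the freed dienol may dimerise by Diels–Alder reaction on handling. The fallback re-aromatises before the silyl group is removed; it sets out from silyl ether 9 and returns at phenol 12. DDQ (CH2Cl2, rt) dehydrogenates the cyclohexa-1,3-diene of 9 (hydride abstraction at one oxygenated sp3 carbon, proton loss from the other) to [3-bromo-2-(2,4-dibromophenoxy)phenoxy](tert-butyl)dimethylsilane F6. This robust aryl silyl ether is then cleaved with TBAF/AcOH in THF to give 12, and step 6 is no longer needed.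

Step 7 (bromination). Bromination may run on to C5 of ring A or to C6' of ring B, or stall at a mixture of mono-bromides. The fallback replaces the single exhaustive bromination by two reagent-controlled stages; it sets out from phenol 12 and returns at target 14. NBS with catalytic diisopropylamine (CH2Cl2, 0 °C) delivers bromine to the open ortho position and should give 3,6-dibromo-2-(2,4-dibromophenoxy)phenol F7. One further equivalent of NBS (MeCN, 0 °C to rt) then brominates the only remaining activated position, para to the hydroxyl, to give 14.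

**Further compounds**
F1 | step 4 | (1S,2S)-3-bromocyclohex-3-ene-1,2-diol | O[C@H]1CCC=C(Br)[C@H]1O
F2 | step 4 | (1S,6S)-2-bromo-6-{[tert-butyl(dimethyl)silyl]oxy}cyclohex-2-en-1-ol | CC(C)(C)[Si](C)(C)O[C@H]1CCC=C(Br)[C@H]1O
F3 | step 4 | tert-butyl{[(1S,2R)-3-bromo-2-(2,4-dibromophenoxy)cyclohex-3-en-1-yl]oxy}dimethylsilane | CC(C)(C)[Si](C)(C)O[C@H]1CCC=C(Br)[C@@H]1Oc1ccc(Br)cc1Br
F4 | step 4 | (1S,2R)-3-bromo-2-(2,4-dibromophenoxy)cyclohex-3-en-1-ol | O[C@H]1CCC=C(Br)[C@@H]1Oc1ccc(Br)cc1Br
F5 | step 4 | (2R)-3-bromo-2-(2,4-dibromophenoxy)cyclohex-3-en-1-one | O=C1CCC=C(Br)[C@@H]1Oc1ccc(Br)cc1Br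
F6 | step 5 | [3-bromo-2-(2,4-dibromophenoxy)phenoxy](tert-butyl)dimethylsilane | CC(C)(C)[Si](C)(C)Oc1cccc(Br)c1Oc1ccc(Br)cc1Br
F7 | step 7 | 3,6-dibromo-2-(2,4-dibromophenoxy)phenol | Oc1c(Br)ccc(Br)c1Oc1ccc(Br)cc1Br
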